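**Plan**

1. Locants: hydrindane C1–C7a (C1 carries the side chain, C4 the gem-dimethyl group, C7a the angular methyl); side chain C8(=C9H2)–C10H(C11H2OAc); lactone O1', C2'(=O), C3'(OH), C4', C5'.
2. Retrosynthetic cuts, in order: the acetate and the lactone C–O bond; C3'–C4' (glyoxylate syn-aldol); C8–C10 (conjugate addition of a 1-(hydrindanyl)vinyl copper reagent to a chiral 4-silyloxycrotonyl imide); C1–C8 (back to the hydrindan-1-one); C4–C5 (opens the cyclohexane ring); C3a–C4 and C7a–C7 (back to 2-methylcyclopent-2-enone).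
3. Forward: the cyclopentane is bought; one pot adds the isopropenyl group and a 2-(ethoxycarbonyl)allyl arm; the cyclohexane ring is then closed at C4–C5; the side chain is joined and the butyrolactone is formed last.
4. Enabling feature: C4 is a quaternary carbon with two methyl groups next to the ring-fusion CH (C3a), i.e. the Markovnikov carbon of an isopropenyl group, and its ring neighbour C5 is an unsubstituted CH2, i.e. the free terminus of an acrylate. Hydrogen-atom transfer therefore gives a tertiary C4 radical that closes the six-membered ring on C5; a temporary ester on C6 activates the acceptor and is removed in steps 3–4.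
5. Stereochemistry: C3a by Cu/NHC catalysis; C7a relayed in the same pot (trans alkylation, which fixes the trans ring fusion); C1 by hydrogenation anti to the angular methyl; C10, C4' and C3' all from one (S)-4-benzyloxazolidinone (conjugate addition, then syn-aldol).

Key step: step 2

Assumption: the antipode of the NHC ligand in step 1 is taken to be the one that delivers the (S)-configured β-carbon; C6 in 7–9 is an epimeric centre of no consequence because it is erased in step 4.

**Step 1**
Reactants: 1 2-methylcyclopent-2-en-1-one; 2 isopropenylmagnesium bromide; 3 ethyl 2-(bromomethyl)prop-2-enoate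
Product: 5 ethyl 2-{[(1S,5S)-1-methyl-2-oxo-5-(prop-1-en-2-yl)cyclopentyl]methyl}prop-2-enoate, via bromomagnesium enolate 4 (not isolated)
Conditions: 2, Cu(OTf)2 (3 mol %), (S)-1-(1-hydroxy-4-methylpentan-2-yl)-3-mesityl-4,5-dihydroimidazolium hexafluorophosphate (4 mol %), Et2O, −30 °C; then 3, THF, −30 → 0 °C
Reagents that add atoms: none
Why: Copper-catalysed asymmetric conjugate addition of a Grignard reagent to an α-substituted cyclic enone with enolate trapping; the chiral NHC–copper complex selects the enone face for C3a, and the magnesium enolate should be alkylated by the reactive allylic bromide (SN2') anti to the new isopropenyl group, which sets C7a and the trans relation of the two arms.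

**Step 2**
Reactants: 5 ethyl 2-{[(1S,5S)-1-methyl-2-oxo-5-(prop-1-en-2-yl)cyclopentyl]methyl}prop-2-enoate
Product: 8 ethyl (3aS,7aS)-4,4,7a-trimethyl-1-oxooctahydro-1H-indene-6-carboxylate (C6 epimers), via tertiary C4 radical 6 (not isolated), via cyclized C6 radical 7 (not isolated)
Conditions: Fe(acac)3 (30 mol %), PhSiH3, EtOH/ethylene glycol, high dilution, 60 °C
Reagents that add atoms: none
Why: Mechanism: the iron hydride formed from Fe(acac)3 and PhSiH3 in ethanol transfers a hydrogen atom to the terminal CH2 of the electron-rich isopropenyl group (Markovnikov), the resulting tertiary radical at C4 adds to the unsubstituted terminus C5 of the 2-(ethoxycarbonyl)allyl arm, and the α-ester radical at C6 is reduced by divalent iron and protonated by the solvent. The closest known reaction type is the iron-mediated reductive olefin–acceptor coupling (hydrogen-atom-transfer Giese reaction) in its intramolecular form. The cyclohexane ring closes in the 6-endo-trig mode, because C5 is the only electrophilic and unhindered acceptor carbon and the 5-exo alternative would attack the substituted α-carbon and build a trans-fused bicyclo[3.3.0]octane. No stereocenter of the target is created (C4 carries two methyl groups); the trans ring fusion is dictated by the trans arrangement of the arms on C3a and C7a from step 1, and the C6 ester centre, set without control on protonation, is removed in step 4. The step needs hydrogen-atom transfer to the isopropenyl group instead of the acrylate and cyclization faster than reduction of the tertiary radical; the first should follow from the preference of the metal hydride for electron-rich 1,1-disubstituted olefins, the second from the matched polarity of a nucleophilic tertiary radical and an acrylate held in the same molecule under dilution.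

**Step 3**
Reactants: 8 ethyl (3aS,7aS)-4,4,7a-trimethyl-1-oxooctahydro-1H-indene-6-carboxylate
Product: 9 (3aS,7aS)-4,4,7a-trimethyl-1-oxooctahydro-1H-indene-6-carboxylic acid (C6 epimers)
Conditions: LiOH, THF/MeOH/H2O, rt; then aq. HCl
Reagents that add atoms: lithium hydroxide, [Li+].[OH-]
Why: Ester saponification; C7a is quaternary and C3a is not enolisable, so no stereocenter of the target is at risk.

**Step 4**
Reactants: 9 (3aS,7aS)-4,4,7a-trimethyl-1-oxooctahydro-1H-indene-6-carboxylic acid
Product: 10 (3aS,7aS)-4,4,7a-trimethyloctahydro-1H-inden-1-one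
Conditions: 9-mesityl-10-phenylacridinium tetrafluoroborate (5 mol %), PhSSPh (10 mol %), i-Pr2NEt (cat.), CF3CH2OH, 450 nm LEDs, rt
Reagents that add atoms: none
Why: Photoredox hydrodecarboxylation: the carboxylate is oxidised by the excited acridinium, loses CO2, and the secondary C6 radical takes a hydrogen atom from thiophenol, which removes the temporary activating group and its stereocenter.

**Step 5**
Reactants: 10 (3aS,7aS)-4,4,7a-trimethyloctahydro-1H-inden-1-one
Product: 11 (3aS,7aS)-4,4,7a-trimethyl-3a,4,5,6,7,7a-hexahydro-3H-inden-1-yl trifluoromethanesulfonate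
Conditions: KN(SiMe3)2, PhNTf2, THF, −78 °C
Reagents that add atoms: N-phenylbis(trifluoromethanesulfonimide), O=S(=O)(N(c1ccccc1)S(=O)(=O)C(F)(F)F)C(F)(F)F
Why: Enolisation can occur only toward C2 because C7a is quaternary, and O-sulfonylation of the potassium enolate should give the enol triflate.

**Step 6**
Reactants: 11 (3aS,7aS)-4,4,7a-trimethyl-3a,4,5,6,7,7a-hexahydro-3H-inden-1-yl trifluoromethanesulfonate; 12 tributyl(1-ethoxyvinyl)stannane
Product: 14 1-[(3aS,7aS)-4,4,7a-trimethyl-3a,4,5,6,7,7a-hexahydro-3H-inden-1-yl]ethan-1-one, via 2-ethoxydiene 13 (not isolated)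
Conditions: Pd(PPh3)4 (5 mol %), LiCl, THF, reflux; then 1 M aq. HCl, rt
Reagents that add atoms: water, O
Why: Stille coupling of the enol triflate with an α-alkoxyvinyl stannane (acyl anion equivalent), followed by acid hydrolysis of the dienyl enol ether, should give the conjugated methyl ketone.

**Step 7**
Reactants: 14 1-[(3aS,7aS)-4,4,7a-trimethyl-3a,4,5,6,7,7a-hexahydro-3H-inden-1-yl]ethan-1-one
Product: 15 1-[(1S,3aS,7aS)-4,4,7a-trimethyloctahydro-1H-inden-1-yl]ethan-1-one
Conditions: H2 (1 atm), 10% Pd/C, EtOAc, rt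
Reagents that add atoms: none
Why: Heterogeneous hydrogenation of the enone from the face opposite the angular C7a methyl group should deliver hydrogen to C1 on the α face and leave the acetyl group cis to the methyl, as in the hydrogenation of steroidal 16-en-20-ones.

**Step 8**
Reactants: 15 1-[(1S,3aS,7aS)-4,4,7a-trimethyloctahydro-1H-inden-1-yl]ethan-1-one
Product: 16 N'-{(E)-1-[(1S,3aS,7aS)-4,4,7a-trimethyloctahydro-1H-inden-1-yl]ethylidene}-2,4,6-tri(propan-2-yl)benzenesulfonohydrazide
Conditions: 2,4,6-triisopropylbenzenesulfonyl hydrazide, conc. HCl (cat.), MeOH, rt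
Reagents that add atoms: 2,4,6-triisopropylbenzenesulfonyl hydrazide, CC(C)c1cc(C(C)C)c(S(=O)(=O)NN)c(C(C)C)c1
Why: Acid-catalysed condensation to the arylsulfonylhydrazone, expected as the E isomer with the N–N bond anti to the bulky ring.

**Step 9**
Reactants: 17 (S)-4-benzyloxazolidin-2-one; 18 acryloyl chloride
Product: 19 (S)-3-acryloyl-4-benzyloxazolidin-2-one
Conditions: Et3N, LiCl, THF, 0 °C → rt
Reagents that add atoms: none
Why: N-acylation of the oxazolidinone under mild lithium chloride/amine activation, which avoids polymerisation of the acrylimide.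

**Step 10**
Reactants: 19 (S)-3-acryloyl-4-benzyloxazolidin-2-one; 20 allyloxy(tert-butyl)dimethylsilane
Product: 21 (4S)-4-benzyl-3-[(2E)-4-{[tert-butyl(dimethyl)silyl]oxy}but-2-enoyl]-1,3-oxazolidin-2-one
Conditions: second-generation Hoveyda–Grubbs catalyst (5 mol %), 20 (3 equiv), CH2Cl2, 40 °C
Reagents that add atoms: none
Why: Olefin cross-metathesis between an electron-poor acrylimide and an excess of an electron-rich terminal olefin, which should give the E enoyl imide.

**Step 11**
Reactants: 16 N'-{(E)-1-[(1S,3aS,7aS)-4,4,7a-trimethyloctahydro-1H-inden-1-yl]ethylidene}-2,4,6-tri(propan-2-yl)benzenesulfonohydrazide; 21 (4S)-4-benzyl-3-[(2E)-4-{[tert-butyl(dimethyl)silyl]oxy}but-2-enoyl]-1,3-oxazolidin-2-one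
Product: 24 (4S)-4-benzyl-3-[(3R)-3-({[tert-butyl(dimethyl)silyl]oxy}methyl)-4-[(1R,3aS,7aS)-4,4,7a-trimethyloctahydro-1H-inden-1-yl]pent-4-enoyl]-1,3-oxazolidin-2-one, via vinyllithium 22 (not isolated), via vinylmagnesium bromide 23 (not isolated)
Conditions: 16, n-BuLi (2.05 equiv), THF, −78 → 0 °C; MgBr2·OEt2, −78 °C; CuBr·SMe2, THF/Me2S, −40 °C; then 21, −40 → −10 °C; aq. NH4Cl
Reagents that add atoms: none
Why: The Shapiro reaction should give the 1-substituted vinyllithium by deprotonation of the methyl group, and after transmetalation the alkenylcopper adds to the magnesium-chelated syn-s-cis enoyl imide from the face opposite the benzyl group, which sets C10.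

**Step 12**
Reactants: 24 conjugate adduct (name as under step 11); 25 ethyl glyoxylate
Product: 27 ethyl (2S,3S,4R)-3-{[(4S)-4-benzyl-2-oxo-1,3-oxazolidin-3-yl]carbonyl}-4-({[tert-butyl(dimethyl)silyl]oxy}methyl)-2-hydroxy-5-[(1R,3aS,7aS)-4,4,7a-trimethyloctahydro-1H-inden-1-yl]hex-5-enoate, via dibutylboron (Z)-enolate 26 (not isolated)
Conditions: Bu2BOTf, Et3N, CH2Cl2, −78 → 0 °C; 25 (freshly distilled), −78 → 0 °C; pH 7 buffer, MeOH, H2O2
Reagents that add atoms: none
Why: Evans syn-aldol reaction: the (Z)-boron enolate reacts with the aldehyde through a closed chair transition state on the enolate face fixed by the auxiliary, which sets C4' and C3' in the syn relation that becomes trans on the lactone.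

**Step 13**
Reactants: 27 aldol adduct (name as under step 12)
Product: 28 ethyl (2S,3S,4R)-3-{[(4S)-4-benzyl-2-oxo-1,3-oxazolidin-3-yl]carbonyl}-2-{[tert-butyl(dimethyl)silyl]oxy}-4-({[tert-butyl(dimethyl)silyl]oxy}methyl)-5-[(1R,3aS,7aS)-4,4,7a-trimethyloctahydro-1H-inden-1-yl]hex-5-enoate
Conditions: TBSOTf, 2,6-lutidine, CH2Cl2, −78 → 0 °C
Reagents that add atoms: tert-butyldimethylsilyl trifluoromethanesulfonate, CC(C)(C)[Si](C)(C)OS(=O)(=O)C(F)(F)F
Why: Silylation of the secondary alcohol prevents hydroxyl-assisted hydride reduction of the neighbouring ester in the next step.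

**Step 14**
Reactants: 28 silylated aldol adduct (name as under step 13)
Product: 30 (3S,4R)-3-{[tert-butyl(dimethyl)silyl]oxy}-4-[(2R)-1-{[tert-butyl(dimethyl)silyl]oxy}-3-[(1R,3aS,7aS)-4,4,7a-trimethyloctahydro-1H-inden-1-yl]but-3-en-2-yl]oxolan-2-one, via γ-hydroxy ester 29 (not isolated)
Conditions: LiBH4, MeOH (1 equiv), THF, 0 °C; then PPTS (cat.), toluene, 50 °C
Reagents that add atoms: none
Why: Hydride should reduce the activated exocyclic imide carbonyl faster than the hindered α-silyloxy ester (reductive removal of the auxiliary), and the γ-hydroxy ester then closes to the five-membered lactone under mild acid.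

**Step 15**
Reactants: 30 bis-silylated lactone (name as under step 14)
Product: 31 (3S,4R)-3-hydroxy-4-[(2R)-1-hydroxy-3-[(1R,3aS,7aS)-4,4,7a-trimethyloctahydro-1H-inden-1-yl]but-3-en-2-yl]oxolan-2-one
Conditions: HF·pyridine, THF/pyridine, 0 °C → rt
Reagents that add atoms: none
Why: Fluoride-mediated cleavage of both silyl ethers under buffered, weakly acidic conditions that leave the lactone and the 1,1-disubstituted olefin untouched.

**Step 16**
Reactants: 31 diol lactone (name as under step 15); 32 acetyl chloride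
Product: 33 (2R)-2-[(3R,4S)-4-hydroxy-5-oxooxolan-3-yl]-3-[(1R,3aS,7aS)-4,4,7a-trimethyloctahydro-1H-inden-1-yl]but-3-en-1-yl acetate (target)
Conditions: 32 (1.05 equiv), 2,4,6-collidine, CH2Cl2, −78 °C
Reagents that add atoms: none
Why: Kinetic acylation should take the primary alcohol in preference to the hindered, electron-poor secondary α-hydroxy lactone alcohol at low temperature with a weak base.

**Compound list**

1 | 2-methylcyclopent-2-en-1-one | CC1=CCCC1=O | starting material
2 | isopropenylmagnesium bromide | CC(=C)[Mg]Br | starting material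
3 | ethyl 2-(bromomethyl)prop-2-enoate | C=C(CBr)C(=O)OCC | starting material
4 | bromomagnesium (S)-2-methyl-3-(prop-1-en-2-yl)cyclopent-1-en-1-olate | CC1=C(O[Mg]Br)CC[C@H]1C(C)=C | intermediate
5 | ethyl 2-{[(1S,5S)-1-methyl-2-oxo-5-(prop-1-en-2-yl)cyclopentyl]methyl}prop-2-enoate | O=C1CC[C@@H](C(C)=C)[C@]1(C)CC(=C)C(=O)OCC | intermediate
6 | tertiary C4 radical derived from 5 by H-atom transfer to the isopropenyl CH2 | O=C1CC[C@@H]([C](C)C)[C@]1(C)CC(=C)C(=O)OCC | intermediate
7 | cyclized C6 (α-ester) radical with the trans-hydrindane skeleton | O=C1CC[C@H]2C(C)(C)C[C](C(=O)OCC)C[C@]12C | intermediate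
8 | ethyl (3aS,7aS)-4,4,7a-trimethyl-1-oxooctahydro-1H-indene-6-carboxylate (C6 epimers) | O=C1CC[C@H]2C(C)(C)CC(C(=O)OCC)C[C@]12C | intermediate
9 | (3aS,7aS)-4,4,7a-trimethyl-1-oxooctahydro-1H-indene-6-carboxylic acid (C6 epimers) | O=C1CC[C@H]2C(C)(C)CC(C(=O)O)C[C@]12C | intermediate
10 | (3aS,7aS)-4,4,7a-trimethyloctahydro-1H-inden-1-one | O=C1CC[C@H]2C(C)(C)CCC[C@]12C | intermediate
11 | (3aS,7aS)-4,4,7a-trimethyl-3a,4,5,6,7,7a-hexahydro-3H-inden-1-yl trifluoromethanesulfonate | O=S(=O)(OC1=CC[C@H]2C(C)(C)CCC[C@]12C)C(F)(F)F | intermediate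
12 | tributyl(1-ethoxyvinyl)stannane | CCCC[Sn](CCCC)(CCCC)C(=C)OCC | starting material
13 | (3aS,7aS)-1-(1-ethoxyvinyl)-4,4,7a-trimethyl-3a,4,5,6,7,7a-hexahydro-3H-indene | CCOC(=C)C1=CC[C@H]2C(C)(C)CCC[C@]12C | intermediate
14 | 1-[(3aS,7aS)-4,4,7a-trimethyl-3a,4,5,6,7,7a-hexahydro-3H-inden-1-yl]ethan-1-one | CC(=O)C1=CC[C@H]2C(C)(C)CCC[C@]12C | intermediate
15 | 1-[(1S,3aS,7aS)-4,4,7a-trimethyloctahydro-1H-inden-1-yl]ethan-1-one | CC(=O)[C@H]1CC[C@H]2C(C)(C)CCC[C@]12C | intermediate
16 | (E)-2,4,6-triisopropylbenzenesulfonylhydrazone of 15 | C/C(=N\NS(=O)(=O)c1c(C(C)C)cc(C(C)C)cc1C(C)C)[C@H]1CC[C@H]2C(C)(C)CCC[C@]12C | intermediate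
17 | (S)-4-benzyloxazolidin-2-one | O=C1N[C@@H](Cc2ccccc2)CO1 | starting material
18 | acryloyl chloride | C=CC(=O)Cl | starting material
19 | (S)-3-acryloyl-4-benzyloxazolidin-2-one | C=CC(=O)N1[C@@H](Cc2ccccc2)COC1=O | intermediate
20 | allyloxy(tert-butyl)dimethylsilane | C=CCO[Si](C)(C)C(C)(C)C | starting material
21 | (4S)-4-benzyl-3-[(2E)-4-{[tert-butyl(dimethyl)silyl]oxy}but-2-enoyl]-1,3-oxazolidin-2-one | CC(C)(C)[Si](C)(C)OC/C=C/C(=O)N1[C@@H](Cc2ccccc2)COC1=O | intermediate
22 | {1-[4,4,7a-trimethyloctahydro-1H-inden-1-yl]vinyl}lithium, ring configuration as in 15 | [Li]C(=C)[C@H]1CC[C@H]2C(C)(C)CCC[C@]12C | intermediate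
23 | {1-[4,4,7a-trimethyloctahydro-1H-inden-1-yl]vinyl}magnesium bromide, ring configuration as in 15 | Br[Mg]C(=C)[C@H]1CC[C@H]2C(C)(C)CCC[C@]12C | intermediate
24 | (4S)-4-benzyl-3-[(3R)-3-({[tert-butyl(dimethyl)silyl]oxy}methyl)-4-[(1R,3aS,7aS)-4,4,7a-trimethyloctahydro-1H-inden-1-yl]pent-4-enoyl]-1,3-oxazolidin-2-one | C=C([C@H]1CC[C@H]2C(C)(C)CCC[C@]12C)[C@H](CO[Si](C)(C)C(C)(C)C)CC(=O)N1[C@@H](Cc2ccccc2)COC1=O | intermediate
25 | ethyl glyoxylate | O=CC(=O)OCC | starting material
26 | dibutylboron (Z)-enolate of 24 | C=C([C@H]1CC[C@H]2C(C)(C)CCC[C@]12C)[C@H](CO[Si](C)(C)C(C)(C)C)/C=C(\OB(CCCC)CCCC)N1[C@@H](Cc2ccccc2)COC1=O | intermediate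
27 | ethyl (2S,3S,4R)-3-{[(4S)-4-benzyl-2-oxo-1,3-oxazolidin-3-yl]carbonyl}-4-({[tert-butyl(dimethyl)silyl]oxy}methyl)-2-hydroxy-5-[(1R,3aS,7aS)-4,4,7a-trimethyloctahydro-1H-inden-1-yl]hex-5-enoate | C=C([C@H]1CC[C@H]2C(C)(C)CCC[C@]12C)[C@H](CO[Si](C)(C)C(C)(C)C)[C@H](C(=O)N1[C@@H](Cc2ccccc2)COC1=O)[C@H](O)C(=O)OCC | intermediate
28 | 2-O-tert-butyldimethylsilyl ether of 27 | C=C([C@H]1CC[C@H]2C(C)(C)CCC[C@]12C)[C@H](CO[Si](C)(C)C(C)(C)C)[C@H](C(=O)N1[C@@H](Cc2ccccc2)COC1=O)[C@H](O[Si](C)(C)C(C)(C)C)C(=O)OCC | intermediate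
29 | ethyl (2S,3R,4R)-2-{[tert-butyl(dimethyl)silyl]oxy}-4-({[tert-butyl(dimethyl)silyl]oxy}methyl)-3-(hydroxymethyl)-5-[(1R,3aS,7aS)-4,4,7a-trimethyloctahydro-1H-inden-1-yl]hex-5-enoate | C=C([C@H]1CC[C@H]2C(C)(C)CCC[C@]12C)[C@H](CO[Si](C)(C)C(C)(C)C)[C@H](CO)[C@H](O[Si](C)(C)C(C)(C)C)C(=O)OCC | intermediate
30 | (3S,4R)-3-{[tert-butyl(dimethyl)silyl]oxy}-4-[(2R)-1-{[tert-butyl(dimethyl)silyl]oxy}-3-[(1R,3aS,7aS)-4,4,7a-trimethyloctahydro-1H-inden-1-yl]but-3-en-2-yl]oxolan-2-one | C=C([C@H]1CC[C@H]2C(C)(C)CCC[C@]12C)[C@H](CO[Si](C)(C)C(C)(C)C)[C@@H]1COC(=O)[C@H]1O[Si](C)(C)C(C)(C)C | intermediate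
31 | (3S,4R)-3-hydroxy-4-[(2R)-1-hydroxy-3-[(1R,3aS,7aS)-4,4,7a-trimethyloctahydro-1H-inden-1-yl]but-3-en-2-yl]oxolan-2-one | C=C([C@H]1CC[C@H]2C(C)(C)CCC[C@]12C)[C@H](CO)[C@@H]1COC(=O)[C@H]1O | intermediate
32 | acetyl chloride | CC(=O)Cl | starting material
33 | (2R)-2-[(3R,4S)-4-hydroxy-5-oxooxolan-3-yl]-3-[(1R,3aS,7aS)-4,4,7a-trimethyloctahydro-1H-inden-1-yl]but-3-en-1-yl acetate | C=C([C@H]1CC[C@H]2C(C)(C)CCC[C@]12C)[C@H](COC(C)=O)[C@@H]1COC(=O)[C@H]1O | target

**Step count and risks**

Total: 16 steps. Longest linear sequence: 14 steps (steps 1–8 and 11–16); steps 9–10 make the imide branch.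

Steps most likely to fail:

1. Step 1: low facial discrimination or incomplete conversion when a hindered alkenyl Grignard reagent is added to the α-substituted enone under copper catalysis. Fallback with a stoichiometric sulfoxide auxiliary on the ring: it sets out from Grignard reagent 2 and bromide 3. Reagent 2 is added under ZnBr2 chelation control to enantiopure (S)-2-[(4-methylphenyl)sulfinyl]cyclopent-2-en-1-one F1, which takes the place of 1 (the sulfoxide antipode is chosen by the chelation model), to give the β-keto sulfoxide adduct F2. C-methylation (K2CO3, MeI, acetone) gives the 2-methyl-2-sulfinyl ketone F3. Me2CuLi then removes the sulfinyl group reductively and forms the regiodefined lithium enolate F4, which is alkylated in the same flask with 3 anti to the isopropenyl group. The fallback returns to the route at 5.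

2. Step 11: protonation or incomplete transmetalation of the hindered alkenyl metal, or slow conjugate addition. Fallback by boron and rhodium instead of lithium and copper: it sets out from 15. Kinetic enolisation (LDA, PhNTf2, THF, −78 °C) gives the 1-substituted vinyl triflate F5. Miyaura borylation (B2pin2, PdCl2(PPh3)2, PPh3, KOPh, toluene, 50 °C) gives the alkenyl pinacol boronate F6. Rhodium-catalysed 1,4-addition (Hayashi–Miyaura reaction; [Rh(cod)OH]2, dioxane/H2O, with (S)-BINAP if the auxiliary alone is not enough) to imide 21 then returns to the route at 24.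

3. Step 14: over-reduction of the ester or of the newly formed lactone, or hydride attack on the ring carbonyl of the auxiliary. Fallback by hydrolytic cleavage and activation–reduction: it sets out from 28. LiOH/H2O2 (THF/H2O, 0 °C) removes the auxiliary and gives the carboxylic acid F7. Isobutyl chloroformate and N-methylmorpholine (THF, −15 °C) give the mixed anhydride F8, which NaBH4 in THF/H2O at −15 °C reduces to hydroxy ester 29 without touching the ethyl ester. PPTS in toluene then closes the lactone, and the fallback returns to the route at 30.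

**Further compounds**

F1 | step 1 | (S)-2-[(4-methylphenyl)sulfinyl]cyclopent-2-en-1-one | Cc1ccc(cc1)[S@](=O)C1=CCCC1=O
F2 | step 1 | 3-(prop-1-en-2-yl)-2-[(4-methylphenyl)sulfinyl]cyclopentan-1-one, C3 as in 5, C2 epimers | Cc1ccc(cc1)[S@](=O)C1C(=O)CC[C@H]1C(C)=C
F3 | step 1 | 2-methyl-3-(prop-1-en-2-yl)-2-[(4-methylphenyl)sulfinyl]cyclopentan-1-one, C3 as in 5, C2 epimers | Cc1ccc(cc1)[S@](=O)C1(C)C(=O)CC[C@H]1C(C)=C
F4 | step 1 | lithium (S)-2-methyl-3-(prop-1-en-2-yl)cyclopent-1-en-1-olate | CC1=C(O[Li])CC[C@H]1C(C)=C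
F5 | step 11 | 1-[4,4,7a-trimethyloctahydro-1H-inden-1-yl]vinyl trifluoromethanesulfonate, ring configuration as in 15 | C=C(OS(=O)(=O)C(F)(F)F)[C@H]1CC[C@H]2C(C)(C)CCC[C@]12C
F6 | step 11 | 4,4,5,5-tetramethyl-2-{1-[4,4,7a-trimethyloctahydro-1H-inden-1-yl]vinyl}-1,3,2-dioxaborolane, ring configuration as in 15 | C=C(B1OC(C)(C)C(C)(C)O1)[C@H]1CC[C@H]2C(C)(C)CCC[C@]12C
F7 | step 14 | carboxylic acid from 28 after removal of the oxazolidinone (C3 carboxyl of the hexenoate chain) | C=C([C@H]1CC[C@H]2C(C)(C)CCC[C@]12C)[C@H](CO[Si](C)(C)C(C)(C)C)[C@H](C(=O)O)[C@H](O[Si](C)(C)C(C)(C)C)C(=O)OCC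
F8 | step 14 | isobutyl carbonic mixed anhydride of F7 | C=C([C@H]1CC[C@H]2C(C)(C)CCC[C@]12C)[C@H](CO[Si](C)(C)C(C)(C)C)[C@H](C(=O)OC(=O)OCC(C)C)[C@H](O[Si](C)(C)C(C)(C)C)C(=O)OCC
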